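The C4(=O)–C4a bond (naphthoquinone numbering) between the quinone ring and the dimethylbenzo ring A is the disconnection on which everything rests. The key step is a Moore–Liebeskind rearrangement: heating a 4-aryl-4-hydroxy-3-methoxycyclobutenone opens the four-membered ring to a dienylketene whose ketene carbon (C4) closes onto C4a, the only free ortho position of ring A, giving the 1,4-hydroquinone that is oxidised in the same flask. The step exploits the 1,4-dioxygenated quinone ring C1–C4, which maps onto methyl semisquarate, with the C2 methoxy group placed by the regiochemistry of aryllithium addition. The precursor is made from a 2-iodobiaryl assembled by Sandmeyer and Suzuki chemistry.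

Key step: step 7

Assumption: the target has no stereocentre and its hindered biaryl axis carries no descriptor, so no stereocontrol is planned; ring A is the dimethylbenzo ring and ring B the trimethoxyphenyl ring.

Step 1
Reactants: 1 2,3-dimethyl-6-nitroaniline
Product: 3 2-bromo-3,4-dimethyl-1-nitrobenzene, via diazonium bromide 2 (not isolated)
Conditions: NaNO2, 48% HBr, 0 °C; then CuBr (cat.), 48% HBr, 60 °C
Reagents that add atoms: hydrogen bromide, Br
Why: Sandmeyer bromination of the weakly basic ortho-nitroaniline should replace NH2 by Br at the carbon flanked by the methyl and nitro groups, so the contiguous 1,2,3,4-pattern of ring A is taken from the starting material and needs no regiocontrol.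

Step 2
Reactants: 3 2-bromo-3,4-dimethyl-1-nitrobenzene; 4 (2,4,5-trimethoxyphenyl)boronic acid
Product: 5 1-(2,3-dimethyl-6-nitrophenyl)-2,4,5-trimethoxybenzene
Conditions: Pd(OAc)2 (cat.), SPhos, K3PO4, toluene/H2O, 90 °C
Reagents that add atoms: none
Why: Suzuki–Miyaura coupling, in which the ortho-nitro group assists oxidative addition and the bulky biarylphosphine should allow the tri-ortho-substituted biaryl bond to form.

Step 3
Reactants: 5 1-(2,3-dimethyl-6-nitrophenyl)-2,4,5-trimethoxybenzene
Product: 6 3,4-dimethyl-2-(2,4,5-trimethoxyphenyl)aniline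
Conditions: H2 (1 atm), 10% Pd/C, EtOAc/EtOH, rt
Reagents that add atoms: none
Why: Catalytic hydrogenation of an aromatic nitro group, with no other reducible function in the molecule.

Step 4
Reactants: 6 3,4-dimethyl-2-(2,4,5-trimethoxyphenyl)aniline
Product: 8 1-(6-iodo-2,3-dimethylphenyl)-2,4,5-trimethoxybenzene, via diazonium tosylate 7 (not isolated)
Conditions: NaNO2, p-TsOH·H2O, KI, MeCN/H2O, 10 °C to rt
Reagents that add atoms: potassium iodide, [K+].[I-]
Why: Sandmeyer-type iododediazoniation through the arenediazonium tosylate, in which iodide itself reduces the diazonium ion so that no copper salt is needed and the low temperature should outrun side reactions of the electron-rich ring B.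

Step 5
Reactants: 9 dimethyl squarate
Product: 11 3-methoxycyclobut-3-ene-1,2-dione, via hydroxycyclobutenone 10 (not isolated)
Conditions: LiAlH(OtBu)3, THF, −78 °C; then 6 M HCl, CH2Cl2, 0 °C to rt
Reagents that add atoms: none
Why: Mono-reduction of one carbonyl by the bulky hydride followed by acid-induced allylic ionisation, water attack at the methoxy-bearing terminus and loss of methanol (1,3-carbonyl transposition) is the established route from dialkyl squarates to alkyl semisquarates.

Step 6
Reactants: 8 1-(6-iodo-2,3-dimethylphenyl)-2,4,5-trimethoxybenzene; 11 3-methoxycyclobut-3-ene-1,2-dione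
Product: 14 4-[3,4-dimethyl-2-(2,4,5-trimethoxyphenyl)phenyl]-4-hydroxy-3-methoxycyclobut-2-en-1-one, via aryllithium 12 (not isolated), via lithium alkoxide 13 (not isolated)
Conditions: n-BuLi, THF, −78 °C; then cannulation into 11, THF, −78 °C; aq NH4Cl
Reagents that add atoms: none
Why: Iodine–lithium exchange followed by 1,2-addition to the carbonyl next to the methoxy-bearing carbon, which is the more electrophilic one because the other carbonyl is a vinylogous ester, as known for organolithium additions to 3-alkoxycyclobutenediones; the carbinol centre forms as a racemate and is erased in step 7.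

Step 7
Reactants: 14 4-[3,4-dimethyl-2-(2,4,5-trimethoxyphenyl)phenyl]-4-hydroxy-3-methoxycyclobut-2-en-1-one
Product: 18 2-methoxy-6,7-dimethyl-8-(2,4,5-trimethoxyphenyl)naphthalene-1,4-dione, via dienylketene 15 (not isolated), via dienone 16 (not isolated), via hydroquinone 17 (not isolated)
Conditions: p-xylene (degassed), 138 °C; then Ag2O, rt
Reagents that add atoms: none
Why: Heating should open the cyclobutenone by 4π conrotatory electrocyclic cleavage of its C(=O)–C(OH)Ar bond, the hydroxyl donor rotating outward so that the aryl group lies cis to the ketene in dienylketene 15. A thermal disrotatory 6π electrocyclisation across the ketene C=C, the enol C=C and the ipso–ortho bond of ring A then joins the ketene carbon (future C4) to the ortho carbon (future C4a), closing the six-membered quinone ring as dienone 16, which tautomerises to hydroquinone 17 and is dehydrogenated by Ag2O to 18. This is the Moore–Liebeskind rearrangement of 4-aryl-4-hydroxycyclobutenones, a known reaction type applied here directly. No stereocentre remains, because the sp3 centres of 14 and 16 both become sp2. The regiochemistry on ring A is secured because the other ortho position carries ring B, the methoxy position is fixed by step 6, and the torquoselectivity is supplied by the hydroxyl group. Ag2O is chosen because it should oxidise the hydroquinone without attacking the electron-rich ring B, which (NH4)2Ce(NO3)6 would endanger.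

Compound list
1 | 2,3-dimethyl-6-nitroaniline | Cc1ccc([N+](=O)[O-])c(N)c1C | starting material
2 | 2,3-dimethyl-6-nitrobenzenediazonium bromide | Cc1ccc([N+](=O)[O-])c([N+]#N)c1C.[Br-] | intermediate
3 | 2-bromo-3,4-dimethyl-1-nitrobenzene | Cc1ccc([N+](=O)[O-])c(Br)c1C | intermediate
4 | (2,4,5-trimethoxyphenyl)boronic acid | COc1cc(OC)c(B(O)O)cc1OC | starting material
5 | 1-(2,3-dimethyl-6-nitrophenyl)-2,4,5-trimethoxybenzene | Cc1ccc([N+](=O)[O-])c(-c2cc(OC)c(OC)cc2OC)c1C | intermediate
6 | 3,4-dimethyl-2-(2,4,5-trimethoxyphenyl)aniline | Cc1ccc(N)c(-c2cc(OC)c(OC)cc2OC)c1C | intermediate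
7 | 3,4-dimethyl-2-(2,4,5-trimethoxyphenyl)benzenediazonium 4-methylbenzenesulfonate | Cc1ccc([N+]#N)c(-c2cc(OC)c(OC)cc2OC)c1C.Cc1ccc(cc1)S(=O)(=O)[O-] | intermediate
8 | 1-(6-iodo-2,3-dimethylphenyl)-2,4,5-trimethoxybenzene | Cc1ccc(I)c(-c2cc(OC)c(OC)cc2OC)c1C | intermediate
9 | dimethyl squarate (3,4-dimethoxycyclobut-3-ene-1,2-dione) | COC1=C(OC)C(=O)C1=O | starting material
10 | 4-hydroxy-2,3-dimethoxycyclobut-2-en-1-one (racemic) | COC1=C(OC)C(O)C1=O | intermediate
11 | 3-methoxycyclobut-3-ene-1,2-dione (methyl semisquarate) | COC1=CC(=O)C1=O | intermediate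
12 | [3,4-dimethyl-2-(2,4,5-trimethoxyphenyl)phenyl]lithium | [Li]c1ccc(C)c(C)c1-c1cc(OC)c(OC)cc1OC | intermediate
13 | lithium 1-[3,4-dimethyl-2-(2,4,5-trimethoxyphenyl)phenyl]-2-methoxy-4-oxocyclobut-2-en-1-olate (racemic) | COC1=CC(=O)C1(O[Li])c1ccc(C)c(C)c1-c1cc(OC)c(OC)cc1OC | intermediate
14 | 4-[3,4-dimethyl-2-(2,4,5-trimethoxyphenyl)phenyl]-4-hydroxy-3-methoxycyclobut-2-en-1-one (racemic) | COC1=CC(=O)C1(O)c1ccc(C)c(C)c1-c1cc(OC)c(OC)cc1OC | intermediate
15 | (3Z)-4-[3,4-dimethyl-2-(2,4,5-trimethoxyphenyl)phenyl]-4-hydroxy-3-methoxybuta-1,3-dien-1-one (aryl cis to the ketene) | O=C=C/C(OC)=C(/O)c1ccc(C)c(C)c1-c1cc(OC)c(OC)cc1OC | intermediate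
16 | 4-hydroxy-3-methoxy-6,7-dimethyl-5-(2,4,5-trimethoxyphenyl)naphthalen-1(8aH)-one (racemic) | COC1=CC(=O)C2C=C(C)C(C)=C(c3cc(OC)c(OC)cc3OC)C2=C1O | intermediate
17 | 2-methoxy-6,7-dimethyl-8-(2,4,5-trimethoxyphenyl)naphthalene-1,4-diol | COc1cc(O)c2cc(C)c(C)c(-c3cc(OC)c(OC)cc3OC)c2c1O | intermediate
18 | 2-methoxy-6,7-dimethyl-8-(2,4,5-trimethoxyphenyl)naphthalene-1,4-dione | COC1=CC(=O)c2cc(C)c(C)c(-c3cc(OC)c(OC)cc3OC)c2C1=O | target

Total step count: 7. Longest linear sequence: 6 steps (steps 1, 2, 3, 4, 6 and 7); step 5 is the convergent branch.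

Steps most likely to fail

Step 7. The tertiary hydroxyl may trap the ketene (lactonisation to a butenolide) if the aryl group rotates outward or if the 6π closure is slowed by the ortho ring B; the free hydroquinone may also be over-oxidised. The fallback sets out from lithium alkoxide 13 and comes back at hydroquinone 17. Alkoxide 13 would be quenched with Me3SiCl instead of NH4Cl to give 4-[3,4-dimethyl-2-(2,4,5-trimethoxyphenyl)phenyl]-3-methoxy-4-(trimethylsilyloxy)cyclobut-2-en-1-one F1, in which lactonisation is impossible. Thermolysis in p-xylene should give the isolable monosilylated hydroquinone 3-methoxy-6,7-dimethyl-5-(2,4,5-trimethoxyphenyl)-4-(trimethylsilyloxy)naphthalen-1-ol F2. Dilute HCl in THF would cleave the silyl ether to 17, which Ag2O oxidises to 18 as a separate, controllable operation.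

Step 6. The hindered aryllithium may attack the methoxy-bearing carbon with loss of methoxide, or the vinylogous-ester carbonyl, and the methyl vinylogous ester may be lost by hydrolysis during handling. The fallback sets out from aryllithium 12 and comes back at target 18. It uses the bulkier and hydrolytically robust isopropyl surrogate 3-(propan-2-yloxy)cyclobut-3-ene-1,2-dione F3, prepared from commercial diisopropyl squarate by the sequence of step 5. Addition of 12 should give 4-[3,4-dimethyl-2-(2,4,5-trimethoxyphenyl)phenyl]-4-hydroxy-3-(propan-2-yloxy)cyclobut-2-en-1-one F4. Thermolysis and Ag2O oxidation as in step 7 should give 6,7-dimethyl-2-(propan-2-yloxy)-8-(2,4,5-trimethoxyphenyl)naphthalene-1,4-dione F5. Acid-catalysed exchange of the vinylogous ester alkoxy group (MeOH, cat. H2SO4, rt) would then give 18.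

Step 4. The diazonium ion may be trapped by the neighbouring methoxy oxygen of ring B (closure to a dibenzofuran with loss of the methyl group), or ring B may undergo nitrosation or azo coupling. The fallback sets out from 1 and comes back at aryllithium 12, with both diazotisations done before ring B is present. Sandmeyer iodination of 1 (NaNO2, H2SO4; KI) would give 2-iodo-3,4-dimethyl-1-nitrobenzene F6. Reduction with Fe and NH4Cl, which leaves the C–I bond, would give 2-iodo-3,4-dimethylaniline F7. Sandmeyer bromination (NaNO2, HBr, CuBr) would give 1-bromo-2-iodo-3,4-dimethylbenzene F8. Chemoselective Suzuki coupling of 4 at the C–I bond (Pd(PPh3)4, Na2CO3, DME/H2O, 70 °C) would give 1-(6-bromo-2,3-dimethylphenyl)-2,4,5-trimethoxybenzene F9. Bromine–lithium exchange with n-BuLi at −78 °C then gives 12.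

Further compounds
F1 | step 7 | 4-[3,4-dimethyl-2-(2,4,5-trimethoxyphenyl)phenyl]-3-methoxy-4-(trimethylsilyloxy)cyclobut-2-en-1-one | COC1=CC(=O)C1(O[Si](C)(C)C)c1ccc(C)c(C)c1-c1cc(OC)c(OC)cc1OC
F2 | step 7 | 3-methoxy-6,7-dimethyl-5-(2,4,5-trimethoxyphenyl)-4-(trimethylsilyloxy)naphthalen-1-ol | COc1cc(O)c2cc(C)c(C)c(-c3cc(OC)c(OC)cc3OC)c2c1O[Si](C)(C)C
F3 | step 6 | 3-(propan-2-yloxy)cyclobut-3-ene-1,2-dione | CC(C)OC1=CC(=O)C1=O
F4 | step 6 | 4-[3,4-dimethyl-2-(2,4,5-trimethoxyphenyl)phenyl]-4-hydroxy-3-(propan-2-yloxy)cyclobut-2-en-1-one | CC(C)OC1=CC(=O)C1(O)c1ccc(C)c(C)c1-c1cc(OC)c(OC)cc1OC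
F5 | step 6 | 6,7-dimethyl-2-(propan-2-yloxy)-8-(2,4,5-trimethoxyphenyl)naphthalene-1,4-dione | CC(C)OC1=CC(=O)c2cc(C)c(C)c(-c3cc(OC)c(OC)cc3OC)c2C1=O
F6 | step 4 | 2-iodo-3,4-dimethyl-1-nitrobenzene | Cc1ccc([N+](=O)[O-])c(I)c1C
F7 | step 4 | 2-iodo-3,4-dimethylaniline | Cc1ccc(N)c(I)c1C
F8 | step 4 | 1-bromo-2-iodo-3,4-dimethylbenzene | Cc1ccc(Br)c(I)c1C
F9 | step 4 | 1-(6-bromo-2,3-dimethylphenyl)-2,4,5-trimethoxybenzene | Cc1ccc(Br)c(-c2cc(OC)c(OC)cc2OC)c1C
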